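## Retrosynthetic overview

1. The target is reached from a labda-8,13E-dien-6-one by α-hydroxylation at C7, α-face hydride reduction of the C6 ketone (gives the axial 6β-OH) and acylation with the isovaleryl unit.
2. The C9–C11 bond comes from an sp2–sp3 Suzuki coupling of a C9 enol triflate with the 9-BBN adduct of a C6 dienyl silyl ether (side chain).
3. The triflate comes from a trans-decalin-6,9-dione; its ring A is closed at C4–C5 by a hydrogen-atom-transfer radical cyclisation of a monocyclic dienone.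
4. Key step: that dienone, with the C10 quaternary stereocentre, arises from an enantioselective desymmetrising 1,2-alkyl shift (semipinacol/quinol type) of a prochiral quinol ketal.
5. The quinol ketal comes from o-cresol (all six carbons of ring B) and homoprenyl bromide; ring B is there first (as the arene), ring A is formed second.

Assumption: the sense of induction of the new chiral acid cannot be predicted, so the catalyst antipode that delivers the (S)-dienone in step 4 is the one used; the enynol of step 7 is bought as the pure E isomer.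

Labdane numbering is used for the bicyclic compounds: C1–C10 decalin, C11–C16 chain on C9, C17 on C8, C18/C19 on C4, C20 on C10.

## Route

Step 1
Reactants: 1 2-methylphenol (o-cresol)
Product: 2 2,6-dimethylphenol
Conditions: MeOH (excess), MgO, 450 °C, gas-phase flow
Reagents that add atoms: methanol, CO
Why: ortho-selective heterogeneous C-methylation of the surface-bound phenoxide (the commercial xylenol process) fills the one free ortho position; no stereocentre.

Step 2
Reactants: 2 2,6-dimethylphenol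
Product: 3 4,4-dimethoxy-2,6-dimethylcyclohexa-2,5-dien-1-one
Conditions: PhI(OAc)2 (2.1 equiv), MeOH, 0 °C → rt
Reagents that add atoms: methanol, CO
Why: twofold hypervalent-iodine oxidative dearomatisation at the free para position (phenol → 4-methoxyphenol → p-quinone monoketal).

Step 3
Reactants: 3 4,4-dimethoxy-2,6-dimethylcyclohexa-2,5-dien-1-one; 4 5-bromo-2-methylpent-2-ene
Product: 6 4,4-dimethoxy-2,6-dimethyl-1-(4-methylpent-3-en-1-yl)cyclohexa-2,5-dien-1-ol, via Grignard reagent 5 (not isolated)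
Conditions: Mg, THF, rt; then 3, −78 → 0 °C; pH 7 buffer
Reagents that add atoms: none
Why: 1,2-Grignard addition to the only carbonyl of the quinone monoketal; the adduct keeps a mirror plane, so it is prochiral and no stereocentre is set yet.

Step 4
Reactants: 6 4,4-dimethoxy-2,6-dimethyl-1-(4-methylpent-3-en-1-yl)cyclohexa-2,5-dien-1-ol
Product: 7 (S)-4-methoxy-2,6-dimethyl-6-(4-methylpent-3-en-1-yl)cyclohexa-2,4-dien-1-one
Conditions: chiral imidodiphosphorimidate Brønsted acid (IDPi, 3 mol %), 5 Å MS, toluene, −20 °C → rt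
Reagents that add atoms: none
Why: Proposed new method: the strong chiral acid ionises the dimethyl ketal to a 4-methoxycyclohexadienyl (arenium-type) cation that is ion-paired with the chiral anion, which also hydrogen-bonds the tertiary OH; the homoprenyl group then shifts 1,2 from the carbinol carbon to one of the two enantiotopic methyl-bearing ring carbons while the O–H proton returns to the anion, aromatisation being impossible because the terminus becomes quaternary, so the choice of terminus sets C10 as S. The closest known reactions are the racemic acid-promoted quinol-to-enedione (dienone–phenol type) 1,2-shift, chiral phosphoric acid-catalysed semipinacol rearrangements and chiral-anion catalysis of oxocarbenium ions.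

Step 5
Reactants: 7 (S)-4-methoxy-2,6-dimethyl-6-(4-methylpent-3-en-1-yl)cyclohexa-2,4-dien-1-one
Product: 10 (4aS,8aS)-2,5,5,8a-tetramethyloctahydronaphthalene-1,4-dione (trans-fused), via cis-fused methyl enol ether 8 (not isolated), via cis-fused dione 9 (not isolated)
Conditions: Fe(acac)3 (0.3 equiv), PhSiH3, EtOH/(CH2OH)2, 60 °C; then 1 M HCl, THF, rt; then NaOMe (0.2 equiv), MeOH, rt
Reagents that add atoms: water, O
Why: MHAT-initiated reductive olefin–enone coupling (radical Giese 6-exo cyclisation): the tertiary C4 radical from the trisubstituted alkene adds to C5, the electron-poor δ-carbon of the dienone, closing ring A cis; hydrolysis of the enol ether unveils the C6 ketone, and base equilibration of the now enolisable C5 gives the more stable trans ring fusion (5S, H anti to the C10 methyl).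

Step 6
Reactants: 10 (4aS,8aS)-2,5,5,8a-tetramethyloctahydronaphthalene-1,4-dione
Product: 14 (4aS,8aS)-2,5,5,8a-tetramethyl-4-[(triethylsilyl)oxy]-4a,5,6,7,8,8a-hexahydronaphthalen-1-yl trifluoromethanesulfonate, via lithium enolate 11 (not isolated), via TES enol ether 12 (not isolated), via potassium dienolate 13 (not isolated)
Conditions: LiN(iPr)2 (1.05 equiv), TESCl, THF, −78 °C; then KN(SiMe3)2 (1.2 equiv), PhNTf2, −78 → 0 °C
Reagents that add atoms: triethylsilyl chloride, CC[Si](Cl)(CC)CC; N-phenylbis(trifluoromethanesulfonimide), O=S(=O)(N(c1ccccc1)S(=O)(=O)C(F)(F)F)C(F)(F)F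
Why: regioselective enolate trapping: kinetic deprotonation takes the unhindered C7 methylene of the C6 ketone and silylation masks that ketone; the second base then removes C8–H, the only α-hydrogen of the C9 ketone (C10 is quaternary), and O-triflation gives the regiodefined tetrasubstituted enol triflate.

Step 7
Reactants: 15 (E)-3-methylpent-2-en-4-yn-1-ol
Product: 16 (E)-tert-butyldimethyl[(3-methylpent-2-en-4-yn-1-yl)oxy]silane
Conditions: TBSCl, imidazole, CH2Cl2, 0 °C → rt
Reagents that add atoms: tert-butyldimethylsilyl chloride, CC(C)(C)[Si](C)(C)Cl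
Why: standard silylation of the primary allylic alcohol; the E alkene of the future C13=C14 bond is bought in.

Step 8
Reactants: 16 (E)-tert-butyldimethyl[(3-methylpent-2-en-4-yn-1-yl)oxy]silane
Product: 17 (E)-tert-butyldimethyl[(3-methylpenta-2,4-dien-1-yl)oxy]silane
Conditions: H2 (1 atm), Pd/CaCO3 poisoned with Pb(OAc)2, quinoline, hexane, rt
Reagents that add atoms: none
Why: Lindlar semi-hydrogenation of the terminal alkyne stops at the vinyl group and leaves the trisubstituted E alkene alone.

Step 9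
Reactants: 14 (4aS,8aS)-2,5,5,8a-tetramethyl-4-[(triethylsilyl)oxy]-4a,5,6,7,8,8a-hexahydronaphthalen-1-yl trifluoromethanesulfonate; 17 (E)-tert-butyldimethyl[(3-methylpenta-2,4-dien-1-yl)oxy]silane
Product: 20 (5S,10S)-15-[(tert-butyldimethylsilyl)oxy]labda-8,13E-dien-6-one, via B-alkyl-9-BBN borane 18 (not isolated), via silyl dienol ether 19 (not isolated)
Conditions: 17, 9-BBN, THF, 0 °C → rt; then 14, PdCl2(dppf) (5 mol %), AsPh3, Cs2CO3, DMF/H2O, 45 °C; then AcOH/THF/H2O, 0 °C
Reagents that add atoms: none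
Why: anti-Markovnikov hydroboration of the monosubstituted vinyl group followed by B-alkyl Suzuki–Miyaura coupling with the enol triflate forms C9–C11 and the tetrasubstituted C8=C9 alkene; mild acid then protonates the silyl dienol ether at its α-carbon (C7) to release the β,γ-unsaturated C6 ketone.

Step 10
Reactants: 20 (5S,10S)-15-[(tert-butyldimethylsilyl)oxy]labda-8,13E-dien-6-one
Product: 23 (5S,7S,10S)-15-[(tert-butyldimethylsilyl)oxy]-7-[(triethylsilyl)oxy]labda-8,13E-dien-6-one (7α-OTES), via potassium dienolate 21 (not isolated), via potassium 7α-alkoxide 22 (not isolated)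
Conditions: KN(SiMe3)2, THF, −78 °C; 2-(phenylsulfonyl)-3-phenyloxaziridine; then TESCl, −78 → −40 °C
Reagents that add atoms: 2-(phenylsulfonyl)-3-phenyloxaziridine, O=S(=O)(c1ccccc1)N1OC1c1ccccc1; triethylsilyl chloride, CC[Si](Cl)(CC)CC
Why: Davis oxidation of the dienolate formed at the doubly activated C7–H (α to C6=O and allylic) occurs at the α-carbon from the α face, opposite the axial C10 and C4 methyl groups (sets 7S, 7α); the alkoxide is silylated in the same flask before the base-sensitive α-ketol can epimerise or isomerise.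

Step 11
Reactants: 23 (5S,7S,10S)-15-[(tert-butyldimethylsilyl)oxy]-7-[(triethylsilyl)oxy]labda-8,13E-dien-6-one
Product: 24 (5S,6S,7S,10S)-15-[(tert-butyldimethylsilyl)oxy]-7-[(triethylsilyl)oxy]labda-8,13E-dien-6-ol (6β-OH)
Conditions: NaBH4, MeOH/THF, −20 → 0 °C
Reagents that add atoms: none
Why: substrate-controlled ketone reduction: the β face of C6 is blocked by the two syn-axial methyl groups on C10 and C4, so hydride enters from the α face and gives the axial 6β-alcohol (6S).

Step 12
Reactants: 24 (5S,6S,7S,10S)-15-[(tert-butyldimethylsilyl)oxy]-7-[(triethylsilyl)oxy]labda-8,13E-dien-6-ol; 25 3-methylbutanoyl chloride (isovaleryl chloride)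
Product: 26 (5S,6S,7S,10S)-15-[(tert-butyldimethylsilyl)oxy]-7-[(triethylsilyl)oxy]labda-8,13E-dien-6-yl 3-methylbutanoate
Conditions: 25 (3 equiv), DMAP, pyridine, 50 °C
Reagents that add atoms: none
Why: DMAP-catalysed acylation of the only free hydroxyl under forcing conditions; O6 and O7 are trans-diaxial, so neither silyl nor acyl migration can occur.

Step 13
Reactants: 26 (5S,6S,7S,10S)-15-[(tert-butyldimethylsilyl)oxy]-7-[(triethylsilyl)oxy]labda-8,13E-dien-6-yl 3-methylbutanoate
Product: 27 (5S,6S,7S,10S)-7,15-dihydroxylabda-8,13E-dien-6-yl 3-methylbutanoate (6β-isovaleroyloxy-labda-8,13E-diene-7α,15-diol)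
Conditions: HF·pyridine, pyridine/THF, 0 °C → rt
Reagents that add atoms: none
Why: buffered fluoride cleavage of both silyl ethers (global desilylation); the hindered ester is untouched and cannot migrate to the anti-periplanar 7α-OH.

## Compound list

1 | 2-methylphenol (o-cresol) | Cc1ccccc1O | starting material
2 | 2,6-dimethylphenol | Cc1cccc(C)c1O | intermediate
3 | 4,4-dimethoxy-2,6-dimethylcyclohexa-2,5-dien-1-one | CC1=CC(OC)(OC)C=C(C)C1=O | intermediate
4 | 5-bromo-2-methylpent-2-ene | CC(C)=CCCBr | starting material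
5 | (4-methylpent-3-en-1-yl)magnesium bromide | CC(C)=CCC[Mg]Br | intermediate (not isolated)
6 | 4,4-dimethoxy-2,6-dimethyl-1-(4-methylpent-3-en-1-yl)cyclohexa-2,5-dien-1-ol (achiral, prochiral) | CC1=CC(OC)(OC)C=C(C)C1(O)CCC=C(C)C | intermediate
7 | (S)-4-methoxy-2,6-dimethyl-6-(4-methylpent-3-en-1-yl)cyclohexa-2,4-dien-1-one | O=C1C(C)=CC(OC)=C[C@]1(C)CCC=C(C)C | intermediate
8 | (4aR,8aS)-4-methoxy-2,5,5,8a-tetramethyl-4a,5,6,7,8,8a-hexahydronaphthalen-1(2H)-one (cis-fused, C2 epimers) | CC1C=C(OC)[C@@H]2C(C)(C)CCC[C@]2(C)C1=O | intermediate (not isolated)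
9 | (4aR,8aS)-2,5,5,8a-tetramethyloctahydronaphthalene-1,4-dione (cis-fused, C2 epimers) | CC1CC(=O)[C@@H]2C(C)(C)CCC[C@]2(C)C1=O | intermediate (not isolated)
10 | (4aS,8aS)-2,5,5,8a-tetramethyloctahydronaphthalene-1,4-dione (trans-fused; C2 configuration inconsequential) | CC1CC(=O)[C@H]2C(C)(C)CCC[C@]2(C)C1=O | intermediate
11 | lithium (4aS,8aS)-2,5,5,8a-tetramethyl-1-oxo-1,2,4a,5,6,7,8,8a-octahydronaphthalen-4-olate | CC1C=C([O-])[C@H]2C(C)(C)CCC[C@]2(C)C1=O.[Li+] | intermediate (not isolated)
12 | (4aS,8aS)-2,5,5,8a-tetramethyl-4-[(triethylsilyl)oxy]-4a,5,6,7,8,8a-hexahydronaphthalen-1(2H)-one | CC1C=C(O[Si](CC)(CC)CC)[C@H]2C(C)(C)CCC[C@]2(C)C1=O | intermediate (not isolated)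
13 | potassium (4aS,8aS)-2,5,5,8a-tetramethyl-4-[(triethylsilyl)oxy]-4a,5,6,7,8,8a-hexahydronaphthalen-1-olate | CC1=C([O-])[C@@]2(C)CCCC(C)(C)[C@@H]2C(O[Si](CC)(CC)CC)=C1.[K+] | intermediate (not isolated)
14 | (4aS,8aS)-2,5,5,8a-tetramethyl-4-[(triethylsilyl)oxy]-4a,5,6,7,8,8a-hexahydronaphthalen-1-yl trifluoromethanesulfonate | CC1=C(OS(=O)(=O)C(F)(F)F)[C@@]2(C)CCCC(C)(C)[C@@H]2C(O[Si](CC)(CC)CC)=C1 | intermediate
15 | (E)-3-methylpent-2-en-4-yn-1-ol | OC/C=C(\C)C#C | starting material
16 | (E)-tert-butyldimethyl[(3-methylpent-2-en-4-yn-1-yl)oxy]silane | CC(C)(C)[Si](C)(C)OC/C=C(\C)C#C | intermediate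
17 | (E)-tert-butyldimethyl[(3-methylpenta-2,4-dien-1-yl)oxy]silane | CC(C)(C)[Si](C)(C)OC/C=C(\C)C=C | intermediate
18 | (E)-9-{5-[(tert-butyldimethylsilyl)oxy]-3-methylpent-3-en-1-yl}-9-borabicyclo[3.3.1]nonane | CC(C)(C)[Si](C)(C)OC/C=C(\C)CCB1C2CCCC1CCC2 | intermediate (not isolated)
19 | (5S,10S)-15-[(tert-butyldimethylsilyl)oxy]-6-[(triethylsilyl)oxy]labda-6,8,13E-triene | CC1=C(CC/C(C)=C/CO[Si](C)(C)C(C)(C)C)[C@@]2(C)CCCC(C)(C)[C@@H]2C(O[Si](CC)(CC)CC)=C1 | intermediate (not isolated)
20 | (5S,10S)-15-[(tert-butyldimethylsilyl)oxy]labda-8,13E-dien-6-one | CC1=C(CC/C(C)=C/CO[Si](C)(C)C(C)(C)C)[C@@]2(C)CCCC(C)(C)[C@@H]2C(=O)C1 | intermediate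
21 | potassium dienolate of 20 (C6 enolate conjugated with C8=C9) | CC1=C(CC/C(C)=C/CO[Si](C)(C)C(C)(C)C)[C@@]2(C)CCCC(C)(C)[C@@H]2C([O-])=C1.[K+] | intermediate (not isolated)
22 | potassium (5S,7S,10S)-15-[(tert-butyldimethylsilyl)oxy]-6-oxolabda-8,13E-dien-7-olate (7α) | CC1=C(CC/C(C)=C/CO[Si](C)(C)C(C)(C)C)[C@@]2(C)CCCC(C)(C)[C@@H]2C(=O)[C@H]1[O-].[K+] | intermediate (not isolated)
23 | (5S,7S,10S)-15-[(tert-butyldimethylsilyl)oxy]-7-[(triethylsilyl)oxy]labda-8,13E-dien-6-one | CC1=C(CC/C(C)=C/CO[Si](C)(C)C(C)(C)C)[C@@]2(C)CCCC(C)(C)[C@@H]2C(=O)[C@H]1O[Si](CC)(CC)CC | intermediate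
24 | (5S,6S,7S,10S)-15-[(tert-butyldimethylsilyl)oxy]-7-[(triethylsilyl)oxy]labda-8,13E-dien-6-ol | CC1=C(CC/C(C)=C/CO[Si](C)(C)C(C)(C)C)[C@@]2(C)CCCC(C)(C)[C@@H]2[C@H](O)[C@H]1O[Si](CC)(CC)CC | intermediate
25 | 3-methylbutanoyl chloride (isovaleryl chloride) | CC(C)CC(Cl)=O | starting material
26 | (5S,6S,7S,10S)-15-[(tert-butyldimethylsilyl)oxy]-7-[(triethylsilyl)oxy]labda-8,13E-dien-6-yl 3-methylbutanoate | CC1=C(CC/C(C)=C/CO[Si](C)(C)C(C)(C)C)[C@@]2(C)CCCC(C)(C)[C@@H]2[C@H](OC(=O)CC(C)C)[C@H]1O[Si](CC)(CC)CC | intermediate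
27 | (5S,6S,7S,10S)-7,15-dihydroxylabda-8,13E-dien-6-yl 3-methylbutanoate | CC1=C(CC/C(C)=C/CO)[C@@]2(C)CCCC(C)(C)[C@@H]2[C@H](OC(=O)CC(C)C)[C@H]1O | target

## Step count and risks

Total step count: 13. Longest linear sequence: 11 (steps 1–6 and 9–13, from o-cresol).

**Step 4 (the proposed new step).** The risks are low enantioselectivity, acid-induced ether formation between the tertiary OH and the side-chain alkene, and a second (dienone–phenol) shift of 7 to an aromatic phenol if the acid is left too long. The fallback uses known chemistry, sets out from 6 and comes back at 7. Dilute aqueous AcOH hydrolyses the ketal of 6 to the prochiral quinol 4-hydroxy-3,5-dimethyl-4-(4-methylpent-3-en-1-yl)cyclohexa-2,5-dien-1-one F1. CF3CO2H in CH2Cl2 then brings about the known racemic acid-promoted quinol-to-enedione 1,2-shift to 2,6-dimethyl-2-(4-methylpent-3-en-1-yl)cyclohex-5-ene-1,4-dione F2. HC(OMe)3/TsOH in MeOH turns its unhindered C4 carbonyl into the methyl dienol ether, racemic 4-methoxy-2,6-dimethyl-6-(4-methylpent-3-en-1-yl)cyclohexa-2,4-dien-1-one F3, and preparative chromatography on a chiral stationary phase gives (S)-7.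

**Step 5.** The risks are hydrogen-atom transfer to the dienone instead of the alkene, γ-protonation of the dienolate, and an incomplete cis → trans equilibration. The fallback closes ring A by a cationic route; it sets out from 7 and comes back at 10. Markovnikov hydrochlorination of the side-chain alkene (TsCl, PhSiH3, Co(BF4)2·6H2O with a salen-type ligand, EtOH) gives (S)-6-(4-chloro-4-methylpentyl)-4-methoxy-2,6-dimethylcyclohexa-2,4-dien-1-one F4. AgOSO2CF3 with 2,6-di-tert-butylpyridine ionises the tertiary chloride and the enol ether carbon C5 closes the ring (SN1 alkylation of an enol ether) to (S)-4-methoxy-2,5,5,8a-tetramethyl-6,7,8,8a-tetrahydronaphthalen-1(5H)-one F5. Conjugate reduction with KBH(sBu)3 gives (8aS)-4-methoxy-2,5,5,8a-tetramethyl-3,5,6,7,8,8a-hexahydronaphthalen-1(2H)-one F6, and aqueous HCl hydrolyses its tetrasubstituted enol ether with protonation of C5 from the less hindered α face to give 10.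

**Step 9.** The risk is slow oxidative addition and transmetalation at a tetrasubstituted triflate next to a quaternary carbon, with loss of the silyl dienol ether under the basic aqueous conditions. The fallback replaces cross-coupling by carbonyl addition; it sets out from 12 (step 6 is stopped after the silylation and 12 is isolated) and 17, and comes back at 19. Hydroboration of 17 with 9-BBN and treatment of borane 18 with I2/NaOMe gives (E)-tert-butyl[(5-iodo-3-methylpent-2-en-1-yl)oxy]dimethylsilane F7. tBuLi converts it into (E)-{5-[(tert-butyldimethylsilyl)oxy]-3-methylpent-3-en-1-yl}lithium F8, which adds with CeCl3 to the free C9 ketone of 12 to give the tertiary alcohol (5S,10S)-15-[(tert-butyldimethylsilyl)oxy]-6-[(triethylsilyl)oxy]labda-6,13E-dien-9-ol F9. Burgess reagent dehydrates F9 toward the conjugated siloxydiene 19, which is hydrolysed to 20 as in step 9.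

Further compounds
F1 | step 4 | 4-hydroxy-3,5-dimethyl-4-(4-methylpent-3-en-1-yl)cyclohexa-2,5-dien-1-one | O=C1C=C(C)C(O)(CCC=C(C)C)C(C)=C1
F2 | step 4 | 2,6-dimethyl-2-(4-methylpent-3-en-1-yl)cyclohex-5-ene-1,4-dione (racemic) | CC1=CC(=O)CC(C)(CCC=C(C)C)C1=O
F3 | step 4 | 4-methoxy-2,6-dimethyl-6-(4-methylpent-3-en-1-yl)cyclohexa-2,4-dien-1-one (racemic) | O=C1C(C)=CC(OC)=CC1(C)CCC=C(C)C
F4 | step 5 | (S)-6-(4-chloro-4-methylpentyl)-4-methoxy-2,6-dimethylcyclohexa-2,4-dien-1-one | O=C1C(C)=CC(OC)=C[C@]1(C)CCCC(C)(C)Cl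
F5 | step 5 | (S)-4-methoxy-2,5,5,8a-tetramethyl-6,7,8,8a-tetrahydronaphthalen-1(5H)-one | CC1=CC(OC)=C2C(C)(C)CCC[C@]2(C)C1=O
F6 | step 5 | (8aS)-4-methoxy-2,5,5,8a-tetramethyl-3,5,6,7,8,8a-hexahydronaphthalen-1(2H)-one | CC1CC(OC)=C2C(C)(C)CCC[C@]2(C)C1=O
F7 | step 9 | (E)-tert-butyl[(5-iodo-3-methylpent-2-en-1-yl)oxy]dimethylsilane | CC(C)(C)[Si](C)(C)OC/C=C(\C)CCI
F8 | step 9 | (E)-{5-[(tert-butyldimethylsilyl)oxy]-3-methylpent-3-en-1-yl}lithium | [Li]CC/C(C)=C/CO[Si](C)(C)C(C)(C)C
F9 | step 9 | (5S,10S)-15-[(tert-butyldimethylsilyl)oxy]-6-[(triethylsilyl)oxy]labda-6,13E-dien-9-ol | CC1C=C(O[Si](CC)(CC)CC)[C@H]2C(C)(C)CCC[C@]2(C)C1(O)CC/C(C)=C/CO[Si](C)(C)C(C)(C)C
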